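4 questions stand on this flask, where substrate and partner give target under catalyst. 3 can be read off the runs, but the east run, with its partner cut to 0.430 M, has to be reckoned.

| flask | substrate | partner | catalyst | time |
|---|---|---|---|---|
| south-east | 1.00 M | 1.50 M | 0.00500 M |  |
| north-west | 0.600 M | 1.10 M | 0.00500 M |  |
| north | 0.500 M | 1.50 M | 0.00500 M |  |
| north-east | 1.00 M | 0.750 M | 0.00500 M |  |
| east | 1.00 M | 0.430 M | 0.00500 M | 22 min |

- south-east run (time / min: [target] / M): 3.7: 0.258; 7.3: 0.426; 11: 0.527; 15: 0.596; 18: 0.624; 22: 0.652
- north-west run (time / min: [target] / M): 3.7: 0.145; 7.3: 0.239; 11: 0.300; 15: 0.341; 18: 0.363; 22: 0.380
- north run (time / min: [target] / M): 3.7: 0.130; 7.3: 0.219; 11: 0.279; 15: 0.323; 18: 0.347; 22: 0.359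
- north-east run (time / min: [target] / M): 3.7: 0.208; 7.3: 0.326; 11: 0.389; 15: 0.417; 18: 0.428; 22: 0.441

(standard deviation of a reading: 0.003 M)

1. apparent order in [substrate] of the starting rate, round the charge of the south-east run (the rate where two percent of its substrate have turned into target) (one fixed amount of target, the same in the runs compared)
2. apparent order in [partner] of the starting rate, round the charge of the south-east run (the rate where two percent of its substrate have turned into target)
3. the north-west run starts with 0.400 M less of substrate and of partner than the south-east run, and with no target. Compared where both hold the same amount of substrate, once fifteen percent of what the north-west run was charged with has turned into target, is the north-west run faster, slower or alike (within a tenth)?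
4. target in the east run at 22 min, as a share of the substrate charged

- Overall: substrate + partner -> target, with catalyst as catalyst.
- Constant volume, constant temperature.
- What is held in complexes is read along with the free species.
- An order is taken over about fifteen percent of the charge, up and down.

We count in fractions of the substrate charge. At the first reading the south-east run has turned 25.8% of its charge and the north run, with half the substrate, has turned 26.0%. That is what first order in substrate looks like (pseudo-first-order, if the partner holds), so our measure is the exponent, the natural logarithm of charge over substrate left.

But a steady flask would grow that exponent in step with the clock. In the south-east run it goes from 0.298 at 3.7 min to 1.06 at 22 min, which is 3.56 times as much on a clock 5.95 times as long. The logarithm has already taken out the falling substrate, so we suspect the partner. The north-east run has half the partner of the south-east run. It keeps 78.1% of the south-east exponent at the first reading, but at the last only 55.1%, close to the partner ratio. Late in these two runs, then, the exponent goes nearly with the partner charged.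

In the north-east run the exponent at 22 min per partner charged is 0.775 M⁻¹; we call this the reach. Carried flat to the east run, it gives 28.4% of the substrate.

The objection is that the reach isn't constant. The south-east run has 0.704 M⁻¹, less than the north-east run, while the north and north-west runs, with less substrate, stand higher at 0.844 M⁻¹ and 0.912 M⁻¹. So we keep to the two runs with the east run's substrate and treat the drift as a correction. Prolonging their line to the east partner raises the reach to 0.806 M⁻¹, and the share to 29.3%. That line may be too steep, though. Over the last interval the south-east run still gains 2.80% of its charge, more than the 1.30% of the north-east run, so the south-east reach is the less finished of the two. We commit to the band between the two shares.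

The forecast, from the same runs, gave orders of 1 in substrate and 0.15 in partner, faster for the north-west run and 29% for the east run, holding that “All of these fit one equilibrium”.

The flask gives orders of 1.0 and 0.20; the north-west run is faster, at 1.4 times the south-east rate at equal substrate; and the east run stands at 28.3%, beside the flat end of our band.

    catalyst + substrate + partner → target + catalyst (59.28 M⁻² min⁻¹)
    partner → lost reagent (0.08400 min⁻¹)
    catalyst + partner ⇌ idle catalyst-reagent complex, settled at all times (2.760 M⁻¹)

That share is a reach of 0.774 M⁻¹ in the east run, beside 0.775 M⁻¹ in the north-east run. The reach stays this short because partner turns into lost reagent, and at 0.0840 min⁻¹ the half-life of that step is 8.25 min, shorter than the 22 min asked. The simulated east run without that step makes 41.5% instead of 28.3%, and its reach rises to 1.25 M⁻¹.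

The earlier runs and the new flask were generated by integration from invented constants; noise was put on by code.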